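**Strategy.** Everything rests on the lower 7-hydroxy-2,3-dihydrobenzofuran. Its aryl carbons C7a and C3a are the ipso carbon and the free ortho carbon of a 3-benzyloxy-4-iodobenzoate, and the C7 oxygen beside C7a is the single ortho blocker that palladium/norbornene catalysis needs. In one operation the ortho C–H is alkylated by the benzylic carbon of an enantiopure glycidic ester (inversion) and the former C–I carbon takes the epoxide oxygen, closing the ring with both aryl bonds (C7a–O1, C3a–C3). The ester is then exchanged for the 2-aryl group. The oxolane half comes from a nitro-Michael/Friedel–Crafts sequence; a ketone links the halves and an ortho-quinone methide/ylide annulation closes the upper dihydrobenzofuran.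

Key step: step 4

Assumption: the stereo-SMILES defines the target (lower benzofuran hydroxylated at C7); in step 10 the named antipode of the chiral controller is taken to give the drawn configuration, the other antipode being equally available should the sense prove opposite. In step 19 the thiolane enantiomer (both are available) is chosen to deliver the drawn configuration.

Step 1
Reactants: 1 methyl 3-hydroxy-4-iodobenzoate
Product: 2 methyl 3-(benzyloxy)-4-iodobenzoate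
Conditions: BnBr, K2CO3, DMF, rt
Reagents that add atoms: benzyl bromide, BrCc1ccccc1
Why: Williamson etherification of the phenoxide installs the benzyl ether that is the later C7 oxygen and the ortho blocker of the key step.

Step 2
Reactants: 3 3,5-bis(benzyloxy)benzaldehyde; 4 tert-butyl 2-(diethoxyphosphoryl)acetate
Product: 5 tert-butyl (2E)-3-[3,5-bis(benzyloxy)phenyl]prop-2-enoate
Conditions: NaH, THF, 0 °C to rt
Reagents that add atoms: none
Why: Horner–Wadsworth–Emmons olefination of an aryl aldehyde with a stabilised phosphonate should give the (E)-cinnamate.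

Step 3
Reactants: 5 tert-butyl (2E)-3-[3,5-bis(benzyloxy)phenyl]prop-2-enoate
Product: 6 tert-butyl (2S,3R)-3-[3,5-bis(benzyloxy)phenyl]oxirane-2-carboxylate
Conditions: Shi ketone (D-fructose-derived, 4,5-di-O-acetyl variant, 30 mol %), Oxone (2KHSO5·KHSO4·K2SO4), NaHCO3, Bu4NHSO4, MeCN–aq. Na2EDTA, 0 °C
Reagents that add atoms: potassium peroxymonosulfate (Oxone), [K+].[O-]S(=O)(=O)OO
Why: Shi asymmetric epoxidation of a trans-cinnamate by the chiral dioxirane (spiro transition state) should give the (2S,3R)-glycidate, whose C3 is the centre relayed to the target.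

Step 4
Reactants: 2 methyl 3-(benzyloxy)-4-iodobenzoate; 6 tert-butyl (2S,3R)-3-[3,5-bis(benzyloxy)phenyl]oxirane-2-carboxylate
Product: 7 2-tert-butyl 5-methyl (2S,3R)-7-(benzyloxy)-3-[3,5-bis(benzyloxy)phenyl]-2,3-dihydro-1-benzofuran-2,5-dicarboxylate
Conditions: Pd(OAc)2 (10 mol %), XPhos (20 mol %), potassium 5-norbornene-2-carboxylate (50 mol %), Cs2CO3, NMP, 80 °C
Reagents that add atoms: none
Why: Proposed new method: oxidative addition of 2 to zerovalent palladium, norbornene insertion and palladation of the only free C–H ortho to iodine (C5; C3 is blocked by the benzyloxy group) give the aryl–norbornyl palladacycle, which opens glycidate 6 at its benzylic carbon in an SN2 step (inversion) to a tetravalent palladium alkyl and forms the aryl–C bond by reductive elimination. After norbornene extrusion the tethered alkoxide sits on the aryl–palladium bond of the former C–I carbon, and C–O reductive elimination from this six-membered chelate closes the dihydrofuran ring (formally a 5-exo closure). The closest known reaction is the palladium/norbornene annulation of ortho-substituted aryl iodides with terminal epoxides to 2,3-dihydrobenzofurans, extended here to a 2,3-disubstituted glycidic ester. C3 of 7 is set stereospecifically by the inversion at the epoxide carbon (the descriptor stays R only because the priorities change) and C2 is carried over unchanged, so the cis ester should result. The step needs regiocontrol on the arene, secured by the positions of I and OBn, and on the epoxide, secured by the preference of soft nucleophiles for the benzylic C3 of 3-arylglycidates over the ester-bearing C2.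

Step 5
Reactants: 7 2-tert-butyl 5-methyl (2S,3R)-7-(benzyloxy)-3-[3,5-bis(benzyloxy)phenyl]-2,3-dihydro-1-benzofuran-2,5-dicarboxylate
Product: 8 (2S,3R)-7-(benzyloxy)-3-[3,5-bis(benzyloxy)phenyl]-5-(methoxycarbonyl)-2,3-dihydro-1-benzofuran-2-carboxylic acid
Conditions: TFA, CH2Cl2, 0 °C to rt
Reagents that add atoms: none
Why: acidolysis of the tert-butyl ester (loss of isobutene) should leave the methyl ester, the benzyl ethers and both stereocentres untouched.

Step 6
Reactants: 8 (2S,3R)-7-(benzyloxy)-3-[3,5-bis(benzyloxy)phenyl]-5-(methoxycarbonyl)-2,3-dihydro-1-benzofuran-2-carboxylic acid; 9 1-(benzyloxy)-4-iodobenzene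
Product: 10 methyl (2R,3R)-7-(benzyloxy)-2-[4-(benzyloxy)phenyl]-3-[3,5-bis(benzyloxy)phenyl]-2,3-dihydro-1-benzofuran-5-carboxylate
Conditions: Ir[dF(CF3)ppy]2(dtbbpy)PF6 (1 mol %), NiCl2·glyme (10 mol %), dtbbpy (15 mol %), Cs2CO3, DMF, blue LEDs, rt
Reagents that add atoms: none
Why: photoredox/nickel decarboxylative arylation of an α-oxy acid, in which the planar C2 radical is captured and arylated on the face anti to the C3 aryl group, should give the trans-(2R,3R) ring whatever the configuration of the acid.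

Step 7
Reactants: 3 3,5-bis(benzyloxy)benzaldehyde
Product: 11 3,5-bis(benzyloxy)-2-bromobenzaldehyde
Conditions: NBS, MeCN, 0 °C to rt
Reagents that add atoms: N-bromosuccinimide, O=C1CCC(=O)N1Br
Why: electrophilic aromatic bromination goes to C2 (para to one benzyloxy group and ortho to the other), the carbon that later carries the upper dihydrobenzofuran.

Step 8
Reactants: 11 3,5-bis(benzyloxy)-2-bromobenzaldehyde
Product: 12 1,5-bis(benzyloxy)-2-bromo-3-[(E)-2-nitroethenyl]benzene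
Conditions: MeNO2, NH4OAc, AcOH, 100 °C
Reagents that add atoms: nitromethane, C[N+](=O)[O-]
Why: Henry condensation with dehydration should give the (E)-nitroalkene.

Step 9
Reactants: 13 1-[4-(benzyloxy)phenyl]ethan-1-one; 14 1,3-bis(benzyloxy)-5-bromobenzene
Product: 15 1-[4-(benzyloxy)phenyl]-2-[3,5-bis(benzyloxy)phenyl]ethan-1-one
Conditions: Pd2(dba)3 (1.5 mol %), Xantphos (3.6 mol %), NaOtBu, THF, 70 °C
Reagents that add atoms: none
Why: palladium-catalysed α-arylation of the methyl ketone enolate (Buchwald–Hartwig type) should stop at the monoarylated deoxybenzoin.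

Step 10
Reactants: 12 1,5-bis(benzyloxy)-2-bromo-3-[(E)-2-nitroethenyl]benzene; 15 1-[4-(benzyloxy)phenyl]-2-[3,5-bis(benzyloxy)phenyl]ethan-1-one
Product: 16 (2R,3S)-1-[4-(benzyloxy)phenyl]-2-[3,5-bis(benzyloxy)phenyl]-3-[3,5-bis(benzyloxy)-2-bromophenyl]-4-nitrobutan-1-one
Conditions: quinine-derived 3,5-bis(trifluoromethyl)phenyl squaramide (10 mol %), toluene, 0 °C
Reagents that add atoms: none
Why: bifunctional organocatalytic Michael addition, in which the squaramide binds the nitro group and the quinuclidine generates the (Z)-enolate of 15, should fix C3 by catalyst control and C2 anti to it through the open transition state of a (Z)-enolate with an (E)-nitroalkene.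

Step 11
Reactants: 16 (2R,3S)-1-[4-(benzyloxy)phenyl]-2-[3,5-bis(benzyloxy)phenyl]-3-[3,5-bis(benzyloxy)-2-bromophenyl]-4-nitrobutan-1-one
Product: 17 (1S,2R,3S)-1-[4-(benzyloxy)phenyl]-2-[3,5-bis(benzyloxy)phenyl]-3-[3,5-bis(benzyloxy)-2-bromophenyl]-4-nitrobutan-1-ol
Conditions: 2-methyl-CBS-oxazaborolidine (20 mol %, the enantiomer that gives the (1S) carbinol), BH3·SMe2, THF, −20 °C
Reagents that add atoms: none
Why: Corey–Bakshi–Shibata reduction with the aryl group as the large substituent should set the (1S) carbinol by reagent control without touching the nitro group.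

Step 12
Reactants: 17 (1S,2R,3S)-1-[4-(benzyloxy)phenyl]-2-[3,5-bis(benzyloxy)phenyl]-3-[3,5-bis(benzyloxy)-2-bromophenyl]-4-nitrobutan-1-ol
Product: 19 (3S,4R,5S)-5-[4-(benzyloxy)phenyl]-4-[3,5-bis(benzyloxy)phenyl]-3-[3,5-bis(benzyloxy)-2-bromophenyl]oxolan-2-ol (anomers), via hydroxy aldehyde 18 (not isolated)
Conditions: NaOMe, MeOH, 0 °C; then aq. TiCl3, NH4OAc, pH 5, rt
Reagents that add atoms: water, O
Why: the reductive Nef reaction of the nitronate with trivalent titanium (McMurry conditions) should give the aldehyde, which the γ-hydroxy group traps at once as the five-membered lactol.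

Step 13
Reactants: 19 (3S,4R,5S)-5-[4-(benzyloxy)phenyl]-4-[3,5-bis(benzyloxy)phenyl]-3-[3,5-bis(benzyloxy)-2-bromophenyl]oxolan-2-ol; 20 (benzyloxy)benzene
Product: 21 (2S,3R,4S,5R)-2,5-bis[4-(benzyloxy)phenyl]-3-[3,5-bis(benzyloxy)phenyl]-4-[3,5-bis(benzyloxy)-2-bromophenyl]oxolane
Conditions: TMSOTf (20 mol %), 20 (5 equiv), CH2Cl2, −40 to 0 °C
Reagents that add atoms: none
Why: Friedel–Crafts C-arylation of the cyclic oxocarbenium ion by the para position of the aryl ether should place the new aryl group trans to the neighbouring aryl, the arrangement that is also thermodynamically preferred (2,3-trans, 3,4-cis, 4,5-trans).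

Step 14
Reactants: 21 (2S,3R,4S,5R)-2,5-bis[4-(benzyloxy)phenyl]-3-[3,5-bis(benzyloxy)phenyl]-4-[3,5-bis(benzyloxy)-2-bromophenyl]oxolane; 10 methyl (2R,3R)-7-(benzyloxy)-2-[4-(benzyloxy)phenyl]-3-[3,5-bis(benzyloxy)phenyl]-2,3-dihydro-1-benzofuran-5-carboxylate
Product: 23 diaryl ketone joining C5 of the lower benzofuran to the oxolane-bearing ring, via aryllithium 22 (not isolated)
Conditions: t-BuLi (2 equiv), THF, −78 °C; then 10, −78 to −40 °C
Reagents that add atoms: none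
Why: bromine–lithium exchange followed by acyl substitution on the methyl ester should stop at the ketone because the di-ortho-substituted product is too hindered for a second addition of the 2,6-disubstituted aryllithium.

Step 15
Reactants: 23 diaryl ketone
Product: 24 ortho-hydroxy diaryl ketone
Conditions: MgBr2·OEt2 (3 equiv), toluene–Et2O, 60 °C
Reagents that add atoms: none
Why: chelation-controlled debenzylation (magnesium bridging the carbonyl and the ortho ether oxygen, bromide removing the benzyl group) should free only the phenol ortho to the ketone, the future ring oxygen of the upper dihydrobenzofuran.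

Step 16
Reactants: 24 ortho-hydroxy diaryl ketone
Product: 25 ortho-hydroxy benzhydrol (carbinol epimers)
Conditions: NaBH4, THF–MeOH, 0 °C to rt
Reagents that add atoms: none
Why: hydride reduction of the aryl ketone gives the carbinol, whose configuration is irrelevant because this carbon becomes trigonal in step 19.

Step 17
Reactants: 25 ortho-hydroxy benzhydrol
Product: 26 ortho-hydroxy benzhydryl 4-tolyl sulfone (epimers)
Conditions: 4-toluenesulfinic acid, CH2Cl2, rt
Reagents that add atoms: 4-toluenesulfinic acid, Cc1ccc(cc1)S(=O)O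
Why: acid-promoted ionisation of the electron-rich, doubly benzylic carbinol and S-alkylation of the sulfinate should give the sulfone, a base-triggered ortho-quinone methide precursor.

Step 18
Reactants: 27 1-(benzyloxy)-4-(bromomethyl)benzene; 28 trans-2,5-dimethylthiolane
Product: 29 trans-1-[4-(benzyloxy)benzyl]-2,5-dimethylthiolan-1-ium bromide
Conditions: acetone, rt
Reagents that add atoms: none
Why: SN2 alkylation of the C2-symmetric sulfide by the benzylic bromide gives a sulfonium salt in which sulfur is not stereogenic.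

Step 19
Reactants: 26 ortho-hydroxy benzhydryl 4-tolyl sulfone; 29 trans-1-[4-(benzyloxy)benzyl]-2,5-dimethylthiolan-1-ium bromide (enantiomer chosen for the configuration of 32)
Product: 32 deca-O-benzyl derivative of the target, via sulfonium ylide 30 (not isolated), via ortho-quinone methide 31 (not isolated)
Conditions: Cs2CO3 (3 equiv), MeCN–CH2Cl2, 0 °C to rt
Reagents that add atoms: none
Why: base turns 26 into the ortho-quinone methide (loss of sulfinate) and 29 into the benzylic ylide, whose addition to the methide carbon (ylide face fixed by the thiolane) and trans-selective displacement of the sulfide by the phenoxide should close the ring in a formal [4+1] annulation that sets (2S,3S).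

Step 20
Reactants: 32 deca-O-benzyl derivative of the target
Product: 33 target
Conditions: H2 (1 atm), 10% Pd/C (palladium on carbon), EtOAc–MeOH, rt
Reagents that add atoms: none
Why: neutral hydrogenolysis of the ten aryl benzyl ethers is chosen because the benzylic ethers of the oxolane and dihydrobenzofuran rings are acid-labile, and it touches no stereocentre.

**Compound list**

1 | methyl 3-hydroxy-4-iodobenzoate | COC(=O)c1ccc(I)c(O)c1 | starting material
2 | methyl 3-(benzyloxy)-4-iodobenzoate | COC(=O)c1ccc(I)c(OCc2ccccc2)c1 | intermediate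
3 | 3,5-bis(benzyloxy)benzaldehyde | O=Cc1cc(OCc2ccccc2)cc(OCc2ccccc2)c1 | starting material
4 | tert-butyl 2-(diethoxyphosphoryl)acetate | CCOP(=O)(OCC)CC(=O)OC(C)(C)C | starting material
5 | tert-butyl (2E)-3-[3,5-bis(benzyloxy)phenyl]prop-2-enoate | CC(C)(C)OC(=O)/C=C/c1cc(OCc2ccccc2)cc(OCc2ccccc2)c1 | intermediate
6 | tert-butyl (2S,3R)-3-[3,5-bis(benzyloxy)phenyl]oxirane-2-carboxylate | CC(C)(C)OC(=O)[C@H]1O[C@@H]1c1cc(OCc2ccccc2)cc(OCc2ccccc2)c1 | intermediate
7 | 2-tert-butyl 5-methyl (2S,3R)-7-(benzyloxy)-3-[3,5-bis(benzyloxy)phenyl]-2,3-dihydro-1-benzofuran-2,5-dicarboxylate (cis) | COC(=O)c1cc(OCc9ccccc9)c2c(c1)[C@@H](c1cc(OCc9ccccc9)cc(OCc9ccccc9)c1)[C@@H](C(=O)OC(C)(C)C)O2 | intermediate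
8 | (2S,3R)-7-(benzyloxy)-3-[3,5-bis(benzyloxy)phenyl]-5-(methoxycarbonyl)-2,3-dihydro-1-benzofuran-2-carboxylic acid | COC(=O)c1cc(OCc9ccccc9)c2c(c1)[C@@H](c1cc(OCc9ccccc9)cc(OCc9ccccc9)c1)[C@@H](C(=O)O)O2 | intermediate
9 | 1-(benzyloxy)-4-iodobenzene | Ic1ccc(OCc2ccccc2)cc1 | starting material
10 | methyl (2R,3R)-7-(benzyloxy)-2-[4-(benzyloxy)phenyl]-3-[3,5-bis(benzyloxy)phenyl]-2,3-dihydro-1-benzofuran-5-carboxylate (trans) | COC(=O)c1cc(OCc9ccccc9)c2c(c1)[C@@H](c1cc(OCc9ccccc9)cc(OCc9ccccc9)c1)[C@H](c1ccc(OCc9ccccc9)cc1)O2 | intermediate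
11 | 3,5-bis(benzyloxy)-2-bromobenzaldehyde | O=Cc1cc(OCc2ccccc2)cc(OCc2ccccc2)c1Br | intermediate
12 | 1,5-bis(benzyloxy)-2-bromo-3-[(E)-2-nitroethenyl]benzene | [O-][N+](=O)/C=C/c1cc(OCc2ccccc2)cc(OCc2ccccc2)c1Br | intermediate
13 | 1-[4-(benzyloxy)phenyl]ethan-1-one | CC(=O)c1ccc(OCc2ccccc2)cc1 | starting material
14 | 1,3-bis(benzyloxy)-5-bromobenzene | Brc1cc(OCc2ccccc2)cc(OCc2ccccc2)c1 | starting material
15 | 1-[4-(benzyloxy)phenyl]-2-[3,5-bis(benzyloxy)phenyl]ethan-1-one | O=C(Cc1cc(OCc2ccccc2)cc(OCc2ccccc2)c1)c1ccc(OCc2ccccc2)cc1 | intermediate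
16 | (2R,3S)-1-[4-(benzyloxy)phenyl]-2-[3,5-bis(benzyloxy)phenyl]-3-[3,5-bis(benzyloxy)-2-bromophenyl]-4-nitrobutan-1-one | Brc1c(OCc9ccccc9)cc(OCc9ccccc9)cc1[C@@H](C[N+](=O)[O-])[C@H](c1cc(OCc9ccccc9)cc(OCc9ccccc9)c1)C(=O)c1ccc(OCc9ccccc9)cc1 | intermediate
17 | (1S,2R,3S)-1-[4-(benzyloxy)phenyl]-2-[3,5-bis(benzyloxy)phenyl]-3-[3,5-bis(benzyloxy)-2-bromophenyl]-4-nitrobutan-1-ol | Brc1c(OCc9ccccc9)cc(OCc9ccccc9)cc1[C@@H](C[N+](=O)[O-])[C@H](c1cc(OCc9ccccc9)cc(OCc9ccccc9)c1)[C@@H](c1ccc(OCc9ccccc9)cc1)O | intermediate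
18 | (2S,3R,4S)-4-[4-(benzyloxy)phenyl]-3-[3,5-bis(benzyloxy)phenyl]-2-[3,5-bis(benzyloxy)-2-bromophenyl]-4-hydroxybutanal (not isolated) | Brc1c(OCc9ccccc9)cc(OCc9ccccc9)cc1[C@@H](C=O)[C@H](c1cc(OCc9ccccc9)cc(OCc9ccccc9)c1)[C@@H](c1ccc(OCc9ccccc9)cc1)O | intermediate
19 | (3S,4R,5S)-5-[4-(benzyloxy)phenyl]-4-[3,5-bis(benzyloxy)phenyl]-3-[3,5-bis(benzyloxy)-2-bromophenyl]oxolan-2-ol (anomers) | Brc1c(OCc9ccccc9)cc(OCc9ccccc9)cc1[C@@H]1[C@H](c2cc(OCc9ccccc9)cc(OCc9ccccc9)c2)[C@@H](c2ccc(OCc9ccccc9)cc2)OC1O | intermediate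
20 | (benzyloxy)benzene | c1ccc(OCc2ccccc2)cc1 | starting material
21 | (2S,3R,4S,5R)-2,5-bis[4-(benzyloxy)phenyl]-3-[3,5-bis(benzyloxy)phenyl]-4-[3,5-bis(benzyloxy)-2-bromophenyl]oxolane | Brc1c(OCc9ccccc9)cc(OCc9ccccc9)cc1[C@@H]1[C@H](c2cc(OCc9ccccc9)cc(OCc9ccccc9)c2)[C@@H](c2ccc(OCc9ccccc9)cc2)O[C@H]1c1ccc(OCc9ccccc9)cc1 | intermediate
22 | {2,4-bis(benzyloxy)-6-[(2R,3S,4R,5S)-2,5-bis[4-(benzyloxy)phenyl]-4-[3,5-bis(benzyloxy)phenyl]oxolan-3-yl]phenyl}lithium (not isolated) | [Li]c1c(OCc9ccccc9)cc(OCc9ccccc9)cc1[C@@H]1[C@H](c2cc(OCc9ccccc9)cc(OCc9ccccc9)c2)[C@@H](c2ccc(OCc9ccccc9)cc2)O[C@H]1c1ccc(OCc9ccccc9)cc1 | intermediate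
23 | [(2R,3R)-7-(benzyloxy)-2-[4-(benzyloxy)phenyl]-3-[3,5-bis(benzyloxy)phenyl]-2,3-dihydro-1-benzofuran-5-yl]{2,4-bis(benzyloxy)-6-[(2R,3S,4R,5S)-2,5-bis[4-(benzyloxy)phenyl]-4-[3,5-bis(benzyloxy)phenyl]oxolan-3-yl]phenyl}methanone | O=C(c1cc(OCc9ccccc9)c2c(c1)[C@@H](c1cc(OCc9ccccc9)cc(OCc9ccccc9)c1)[C@H](c1ccc(OCc9ccccc9)cc1)O2)c1c(OCc9ccccc9)cc(OCc9ccccc9)cc1[C@@H]1[C@H](c2cc(OCc9ccccc9)cc(OCc9ccccc9)c2)[C@@H](c2ccc(OCc9ccccc9)cc2)O[C@H]1c1ccc(OCc9ccccc9)cc1 | intermediate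
24 | [(2R,3R)-7-(benzyloxy)-2-[4-(benzyloxy)phenyl]-3-[3,5-bis(benzyloxy)phenyl]-2,3-dihydro-1-benzofuran-5-yl]{4-(benzyloxy)-2-hydroxy-6-[(2R,3S,4R,5S)-2,5-bis[4-(benzyloxy)phenyl]-4-[3,5-bis(benzyloxy)phenyl]oxolan-3-yl]phenyl}methanone | O=C(c1cc(OCc9ccccc9)c2c(c1)[C@@H](c1cc(OCc9ccccc9)cc(OCc9ccccc9)c1)[C@H](c1ccc(OCc9ccccc9)cc1)O2)c1c(O)cc(OCc9ccccc9)cc1[C@@H]1[C@H](c2cc(OCc9ccccc9)cc(OCc9ccccc9)c2)[C@@H](c2ccc(OCc9ccccc9)cc2)O[C@H]1c1ccc(OCc9ccccc9)cc1 | intermediate
25 | 5-(benzyloxy)-2-{[(2R,3R)-7-(benzyloxy)-2-[4-(benzyloxy)phenyl]-3-[3,5-bis(benzyloxy)phenyl]-2,3-dihydro-1-benzofuran-5-yl](hydroxy)methyl}-3-[(2R,3S,4R,5S)-2,5-bis[4-(benzyloxy)phenyl]-4-[3,5-bis(benzyloxy)phenyl]oxolan-3-yl]phenol (carbinol epimers) | OC(c1cc(OCc9ccccc9)c2c(c1)[C@@H](c1cc(OCc9ccccc9)cc(OCc9ccccc9)c1)[C@H](c1ccc(OCc9ccccc9)cc1)O2)c1c(O)cc(OCc9ccccc9)cc1[C@@H]1[C@H](c2cc(OCc9ccccc9)cc(OCc9ccccc9)c2)[C@@H](c2ccc(OCc9ccccc9)cc2)O[C@H]1c1ccc(OCc9ccccc9)cc1 | intermediate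
26 | 5-(benzyloxy)-2-{[(2R,3R)-7-(benzyloxy)-2-[4-(benzyloxy)phenyl]-3-[3,5-bis(benzyloxy)phenyl]-2,3-dihydro-1-benzofuran-5-yl](4-methylbenzenesulfonyl)methyl}-3-[(2R,3S,4R,5S)-2,5-bis[4-(benzyloxy)phenyl]-4-[3,5-bis(benzyloxy)phenyl]oxolan-3-yl]phenol (epimers) | Cc1ccc(cc1)S(=O)(=O)C(c1cc(OCc9ccccc9)c2c(c1)[C@@H](c1cc(OCc9ccccc9)cc(OCc9ccccc9)c1)[C@H](c1ccc(OCc9ccccc9)cc1)O2)c1c(O)cc(OCc9ccccc9)cc1[C@@H]1[C@H](c2cc(OCc9ccccc9)cc(OCc9ccccc9)c2)[C@@H](c2ccc(OCc9ccccc9)cc2)O[C@H]1c1ccc(OCc9ccccc9)cc1 | intermediate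
27 | 1-(benzyloxy)-4-(bromomethyl)benzene | BrCc1ccc(OCc2ccccc2)cc1 | starting material
28 | trans-2,5-dimethylthiolane (one enantiomer; the SMILES of 28–30 and F5 are written without its stereodescriptors) | CC1CCC(C)S1 | starting material
29 | trans-1-[4-(benzyloxy)benzyl]-2,5-dimethylthiolan-1-ium bromide | CC1CCC(C)[S+]1Cc1ccc(OCc2ccccc2)cc1.[Br-] | intermediate
30 | [4-(benzyloxy)phenyl](trans-2,5-dimethylthiolan-1-ium-1-yl)methanide (not isolated) | CC1CCC(C)[S+]1[CH-]c1ccc(OCc2ccccc2)cc1 | intermediate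
31 | 3-(benzyloxy)-6-{[(2R,3R)-7-(benzyloxy)-2-[4-(benzyloxy)phenyl]-3-[3,5-bis(benzyloxy)phenyl]-2,3-dihydro-1-benzofuran-5-yl]methylidene}-5-[(2R,3S,4R,5S)-2,5-bis[4-(benzyloxy)phenyl]-4-[3,5-bis(benzyloxy)phenyl]oxolan-3-yl]cyclohexa-2,4-dien-1-one (not isolated) | O=C1C=C(OCc9ccccc9)C=C([C@@H]2[C@H](c3cc(OCc9ccccc9)cc(OCc9ccccc9)c3)[C@@H](c3ccc(OCc9ccccc9)cc3)O[C@H]2c2ccc(OCc9ccccc9)cc2)C1=Cc1cc(OCc9ccccc9)c2c(c1)[C@@H](c1cc(OCc9ccccc9)cc(OCc9ccccc9)c1)[C@H](c1ccc(OCc9ccccc9)cc1)O2 | intermediate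
32 | deca-O-benzyl derivative of the target: (2S,3S) upper dihydrobenzofuran, (2R,3R) lower dihydrobenzofuran, (2S,3R,4S,5R) oxolane, all ten phenolic oxygens benzylated | c9ccccc9COc1ccc([C@H]2Oc3cc(OCc9ccccc9)cc([C@@H]4[C@H](c5cc(OCc9ccccc9)cc(OCc9ccccc9)c5)[C@@H](c5ccc(OCc9ccccc9)cc5)O[C@H]4c4ccc(OCc9ccccc9)cc4)c3[C@@H]2c2cc(OCc9ccccc9)c3c(c2)[C@@H](c2cc(OCc9ccccc9)cc(OCc9ccccc9)c2)[C@H](c2ccc(OCc9ccccc9)cc2)O3)cc1 | intermediate
33 | 5-[(2S,3R,4S,5R)-4-[(2S,3S)-3-[(2R,3R)-3-(3,5-dihydroxyphenyl)-7-hydroxy-2-(4-hydroxyphenyl)-2,3-dihydro-1-benzofuran-5-yl]-6-hydroxy-2-(4-hydroxyphenyl)-2,3-dihydro-1-benzofuran-4-yl]-2,5-bis(4-hydroxyphenyl)oxolan-3-yl]benzene-1,3-diol | Oc1ccc([C@H]2Oc3cc(O)cc([C@@H]4[C@H](c5cc(O)cc(O)c5)[C@@H](c5ccc(O)cc5)O[C@H]4c4ccc(O)cc4)c3[C@@H]2c2cc(O)c3c(c2)[C@@H](c2cc(O)cc(O)c2)[C@H](c2ccc(O)cc2)O3)cc1 | target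

**Totals.** 20 steps in all; the longest linear sequence is 12 steps (steps 7, 8, 10–17, 19, 20, from 3).

**Steps most likely to fail**

Step 4 (Proposed new method). The palladacycle may fail to attack a secondary benzylic epoxide carbon, may open the glycidate at C2 instead, or the palladium alkoxide may undergo β-hydride elimination before the C–O bond forms. The fallback uses known chemistry, sets out from 2 and comes back at 10. Miyaura borylation of 2 (B2pin2, PdCl2(dppf), KOAc) and oxidation (NaBO3) would give methyl 3-(benzyloxy)-4-hydroxybenzoate F1. Magnesium-mediated ortho-formylation (MgCl2, Et3N, paraformaldehyde) at the only free ortho position would give methyl 3-(benzyloxy)-5-formyl-4-hydroxybenzoate F2, and Boc2O/DMAP would give methyl 3-(benzyloxy)-4-[(tert-butoxycarbonyl)oxy]-5-formylbenzoate F3. Addition of [3,5-bis(benzyloxy)phenyl]magnesium bromide F4 (from 14 and Mg) at −78 °C triggers carbonate migration and 1,4-elimination. The resulting electrophile is trapped in the same flask by the ylide of trans-1-[4-(benzyloxy)benzyl]-2,5-dimethylthiolan-1-ium bromide F5 (from 27 and whichever enantiomer of 28 delivers the (2R,3R) dihydrobenzofuran), giving 10 by the same [4+1] annulation as in step 19.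

Step 10. Deprotonation of the weakly acidic ketone may be slow, and control at the enolisable α-centre (anti/syn ratio) or of the absolute sense may be poor.

Step 19. The crowded ortho-quinone methide may be captured by adventitious nucleophiles or oligomerise, and the ylide may add with poor facial selectivity. The fallback sets out from 24 and comes back at 32. O-Alkylation of 24 with 27 (K2CO3, DMF) gives the 4-(benzyloxy)benzyl ether of 24 F6, and hydrazine (N2H4·H2O, AcOH, EtOH, 80 °C) gives its hydrazone F7. Oxidation with MnO2 and rhodium-carbene insertion into the benzylic C–H bond (Rh2(S-PTAD)4, same flask) should give the cis-(2R,3S) epimer of 32 at C2 of the upper dihydrobenzofuran F8. A catalytic amount of TFA then epimerises C2 through the ring-opened 4-alkoxybenzyl cation to the trans compound 32.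

**Further compounds**

F1 | step 4 | methyl 3-(benzyloxy)-4-hydroxybenzoate | COC(=O)c1ccc(O)c(OCc2ccccc2)c1
F2 | step 4 | methyl 3-(benzyloxy)-5-formyl-4-hydroxybenzoate | COC(=O)c1cc(C=O)c(O)c(OCc2ccccc2)c1
F3 | step 4 | methyl 3-(benzyloxy)-4-[(tert-butoxycarbonyl)oxy]-5-formylbenzoate | COC(=O)c1cc(C=O)c(OC(=O)OC(C)(C)C)c(OCc2ccccc2)c1
F4 | step 4 | [3,5-bis(benzyloxy)phenyl]magnesium bromide | Br[Mg]c1cc(OCc2ccccc2)cc(OCc2ccccc2)c1
F5 | step 4 | trans-1-[4-(benzyloxy)benzyl]-2,5-dimethylthiolan-1-ium bromide (as 29, but with the enantiomer chosen for 10 rather than for 32) | CC1CCC(C)[S+]1Cc1ccc(OCc2ccccc2)cc1.[Br-]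
F6 | step 19 | 4-(benzyloxy)benzyl ether of 24 at the phenol ortho to the ketone | O=C(c1cc(OCc9ccccc9)c2c(c1)[C@@H](c1cc(OCc9ccccc9)cc(OCc9ccccc9)c1)[C@H](c1ccc(OCc9ccccc9)cc1)O2)c1c(OCc3ccc(OCc9ccccc9)cc3)cc(OCc9ccccc9)cc1[C@@H]1[C@H](c2cc(OCc9ccccc9)cc(OCc9ccccc9)c2)[C@@H](c2ccc(OCc9ccccc9)cc2)O[C@H]1c1ccc(OCc9ccccc9)cc1
F7 | step 19 | hydrazone of F6 | NN=C(c1cc(OCc9ccccc9)c2c(c1)[C@@H](c1cc(OCc9ccccc9)cc(OCc9ccccc9)c1)[C@H](c1ccc(OCc9ccccc9)cc1)O2)c1c(OCc3ccc(OCc9ccccc9)cc3)cc(OCc9ccccc9)cc1[C@@H]1[C@H](c2cc(OCc9ccccc9)cc(OCc9ccccc9)c2)[C@@H](c2ccc(OCc9ccccc9)cc2)O[C@H]1c1ccc(OCc9ccccc9)cc1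
F8 | step 19 | cis-(2R,3S) epimer of 32 at C2 of the upper dihydrobenzofuran | c9ccccc9COc1ccc([C@@H]2Oc3cc(OCc9ccccc9)cc([C@@H]4[C@H](c5cc(OCc9ccccc9)cc(OCc9ccccc9)c5)[C@@H](c5ccc(OCc9ccccc9)cc5)O[C@H]4c4ccc(OCc9ccccc9)cc4)c3[C@@H]2c2cc(OCc9ccccc9)c3c(c2)[C@@H](c2cc(OCc9ccccc9)cc(OCc9ccccc9)c2)[C@H](c2ccc(OCc9ccccc9)cc2)O3)cc1
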